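## Structural features

The target is a 2-aryl-2,3-dihydro-4H-chromen-4-one, a dihydroflavonol methylated at the C3 oxygen. Aromatic ring A is fused through C4a and C8a to the oxygen heterocycle ring C, and C2 of ring C carries aryl ring B. Ring A bears three adjacent methoxy groups at C5, C6 and C7; ring B is a 4-methoxyphenyl group with free phenols at its positions 3 and 5. The only stereocentres are the neighbours C2 (aryl, O1) and C3 (methoxy), both R, which places the two substituents trans and equatorial on ring C. The fragile points are these: the C3 hydrogen is next to the C4 carbonyl and can epimerise, base can open ring C by expelling the O1 phenoxide from the C4 enolate (which would erase C2), the C5 methoxy group beside the carbonyl is open to Lewis-acid demethylation, and the ring B phenols must stay masked until the end. The carbon skeleton is simple, two arenes joined by a three-atom bridge, so the real difficulty is to set the C2/C3 pair in absolute and relative terms in a β-oxygenated α-alkoxy ketone and to keep it through ring closure. The key step uses the fact that C3 carries the methoxy oxygen, the bond to the C4 carbonyl and the bond to C2, which is the pattern left when a ketocarbene carbon picks up an alcohol and then an aldehyde. C8a of ring A is marked with bromine so that the C2 oxygen can be joined to it afterwards without touching either stereocentre.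

## Logic of the disconnections

12 to 11: the two benzylic O–CH2 bonds on ring B are cut. Free phenols would compete with 8 for the carbene and would interfere with the base-mediated ring closure, so they are carried as benzyl ethers. The gain is a fully protected, neutral late intermediate. The demand is a hydrogenolysis that spares the C4 ketone and the cyclic benzylic C2–O1 bond.

11 to 10: the C8a–O1 bond is cut. The oxygen stays on C2, so the forward closure does not break any bond at a stereocentre and is retentive. Ring C disappears and the stereodiad becomes an open-chain anti aldol pattern. The forward aryl C–O coupling must be faster than retro-aldol cleavage, enolisation at C3 and β-hydride elimination, and it needs a halogen at C8a.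

10 to 4, 7 and 8: the C2–C3 bond and the C3–O(methyl) bond are cut. C3 is the one atom bonded to the carbonyl, the methoxy oxygen and C2, so it is treated as a carbene carbon. Three achiral pieces result, two of them of similar size, and both stereocentres are created in one convergent step. The forward step must trap the ylide with 7 faster than it collapses to plain O–H insertion, and the chiral acid must deliver the anti (2R,3R) adduct.

4 to 2 (through 3): the C=N bond of the diazo group is cut. Diazo transfer to an activated methyl ketone replaces the acid chloride/diazomethane route, so no diazomethane is handled and two steps are saved. The demand is a temporary activation of the methyl group, because a simple ketone enolate does not accept a diazo group cleanly.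

2 to 1: the aryl–acyl bond (C4a–C4) is cut. In 1 the two free ring positions are equivalent, each ortho to one methoxy group, para to another and ortho to bromine, so acylation can give only one isomer. The gain is a commercial arene. The Lewis acid must not cleave the methoxy group that ends up beside the new carbonyl.

7 to 6: the formyl C–H bond is traced back to the ester C–OMe bond, because the ester is the commercial oxidation level. The demand is a hydride reduction that stops at the aldehyde.

6 to 5: the two O–benzyl bonds are cut. This is a plain double O-alkylation of a commercial diphenol with no selectivity issue.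

## Other disconnections considered

Alternative 1: The cut runs through ring A itself, at C4a–C8a and C7–C8, so neither ring A nor ring C exists before the key step.
- Forward step: the tethered cyclobutenone ynol ether A1 would be heated. Four-electron ring opening gives a vinylketene, [2+2] addition to the ethynyl ether and a second ring opening give a dienylketene, and six-electron closure with tautomerisation would give the chromanol A2 (intramolecular Danheiser benzannulation).
- In its favour: the oxygenation pattern of ring A follows from connectivity alone, and two rings and two C–C bonds form without any reagent.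
- Better than the chosen plan on one point: C4 is at the alcohol level during the cascade, so C3 has no acidic hydrogen and cannot epimerise. In the chosen plan C3 sits beside a ketone during a base-mediated step.
- Against it here: the C2/C3 pair must already be present in A1, so the cascade solves none of the stereochemical problem. A1 also combines a secondary benzylic alkynyl ether, which can rearrange sigmatropically or lose ketene by a retro-ene path on warming, with a cyclobutenone that opens only on heating. Four operations would remain after A2: methylation of the C7 phenol, desilylation, oxidation at C4 and debenzylation.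
- Comparison: structurally it builds an aromatic ring that can be bought with all three oxygens in place, whereas the chosen plan makes only the three-atom bridge. Mechanistically a thermal pericyclic cascade has no competing bimolecular pathway, which is an advantage over a three-component trapping, but its thermal window is narrow. In step count it would be clearly longer than seven steps.

Alternative 2: The cut is the same C2–C3 bond, but in a substrate where O1 already links ring A to the benzylic carbon of ring B.
- Forward step: the diazoketone A3 would be treated with the enantiomer of Rh2(PTTL)4 (dirhodium tetrakis[N-phthaloyl-tert-leucinate]) that gives the (2S) product. The carbene would insert into one of the two enantiotopic O–CH2 hydrogens and give the flavanone A4, closing ring C and setting C2. A4 is (2S) only because C3 is a methylene group; its arrangement in space is that of 12.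
- In its favour: the C–H bond is activated by both oxygen and aryl. A3 needs only an ether formation and a diazo transfer, so its preparation is equal in effort to that of 4.
- Better than the chosen plan on one point: ring closure and C–C bond formation coincide, so no aryl halide, no palladium step and no retro-aldol-prone β-hydroxy ketone are involved.
- Against it here: C3 arrives without its oxygen. An enolate oxidation and an O-methylation would have to follow under basic conditions, where flavanones open by β-elimination of the phenoxide and C2 is put at risk, and the trans relation would rest on substrate control alone. The ether oxygen can also attack the carbene to give a five-membered cyclic oxonium ylide followed by a [1,2] benzyl shift, and six-membered C–H insertion has to win against this normally favoured pathway.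
- Comparison: the mechanistic family is the same (a rhodium carbene from an aryl diazoketone). Catalyst control of one centre is arguably more secure than control of two centres in a three-component event, and on that point the alternative is at least equal. The later oxygenation at C3 makes it longer by about two steps and moves the base-sensitivity problem to a worse place.

Alternative 3: The cut is C4a–C5, so ring A is made last from a polycarbonyl chain on a preformed ring C.
- Forward step: with Mg(OMe)2 the extended enolate of the dihydropyranone keto ester A5 would attack its terminal ester through C4a. Loss of methanol and enolisation would give the resorcinol-type flavanone A6.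
- In its favour: the closure is biomimetic and needs neither diazo compounds nor a precious metal, and on handling hazards it is better than the chosen plan. C2 and C3 would be carried in a ring in which the trans arrangement is the stable one, which is equal to the situation in the chosen plan after step 6.
- Against it here: A6 has free hydroxyls at C5 and C7, so two O-methylations would be needed. The one at the chelated C5 hydroxyl requires forcing base, which endangers C3 and, through ring opening, C2. In A5 the C3 hydrogen is already next to a carbonyl while Mg(OMe)2 is present. A5 is also much harder to assemble than the trimethoxyarene it replaces.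
- Comparison: structurally the alternative spends its key step on a ring that is commercially trivial, while the chosen plan spends it on the two stereocentres. Mechanistically an intramolecular Claisen condensation is robust and free of chemoselectivity questions among three components, which is a point for the alternative. In step count it would be much longer.

Key step: step 5

Remarks and assumptions:
- The route is written for the enantiomer of the phosphoric acid that leads to the (2R,3R) series in step 5.
- Remark on the structures: the open-chain adduct 10 and the target 12 both carry (2R,3R). Ring closure breaks no bond at a stereocentre and the priority order at both centres is unchanged, so the anti aldol corresponds to the trans flavanone.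
- Design remark: the skeleton of 4 is unchanged, but it is reached in two steps by acylation and deacylative diazo transfer, with a thermally stable sulfonyl azide, so no diazomethane is used. 4 is kept cold and in solution and is not distilled. 7 is reached in two steps.
- Compounds 1, 5 and 8 are taken as commercial.

## Route

Step 1
Reactants: 1 5-bromo-1,2,3-trimethoxybenzene
Product: 2 1-(6-bromo-2,3,4-trimethoxyphenyl)ethan-1-one
Conditions: AcCl, SnCl4, CH2Cl2, −10 to 0 °C
Reagents that add atoms: acetyl chloride, CC(Cl)=O
Why: Friedel–Crafts acylation; the two free positions of 1 are equivalent, each para to one methoxy group and ortho to another, so only one isomer can form. The mild Lewis acid and low temperature are chosen to limit cleavage of the methoxy group next to the new carbonyl.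

Step 2
Reactants: 2 1-(6-bromo-2,3,4-trimethoxyphenyl)ethan-1-one
Product: 4 1-(6-bromo-2,3,4-trimethoxyphenyl)-2-diazoethan-1-one, via trifluoroacetyl ketone 3 (not isolated)
Conditions: LiN(SiMe3)2, THF, −78 °C; CF3CO2CH2CF3; then 4-AcNHC6H4SO2N3, Et3N, H2O, MeCN, rt
Reagents that add atoms: 4-acetamidobenzenesulfonyl azide, CC(=O)Nc1ccc(cc1)S(=O)(=O)N=[N+]=[N-] (the two diazo nitrogens); 2,2,2-trifluoroethyl trifluoroacetate, O=C(OCC(F)(F)F)C(F)(F)F (trifluoroacetyl group of 3 only, lost again before 4)
Why: Claisen-type trifluoroacetylation of the lithium enolate activates the methyl group, and deacylative Regitz diazo transfer then moves the trifluoroacetyl group to the sulfonamide nitrogen and leaves the terminal diazoketone. The aryl bromide and the methyl ethers are inert to the amide base at −78 °C and to the amine at room temperature.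

Step 3
Reactants: 5 methyl 3,5-dihydroxy-4-methoxybenzoate
Product: 6 methyl 3,5-bis(benzyloxy)-4-methoxybenzoate
Conditions: BnBr, K2CO3, DMF, 60 °C
Reagents that add atoms: benzyl bromide, BrCc1ccccc1
Why: Williamson ether synthesis on both phenols; the methyl ester and the methyl ether are stable to carbonate in DMF.

Step 4
Reactants: 6 methyl 3,5-bis(benzyloxy)-4-methoxybenzoate
Product: 7 3,5-bis(benzyloxy)-4-methoxybenzaldehyde
Conditions: NaAlH2(OCH2CH2OMe)2, pyrrolidine, toluene/THF, 0 °C; aq. HCl
Reagents that add atoms: none
Why: Partial hydride reduction of an aromatic ester with an amine-modified alkoxyaluminium hydride; the tetrahedral amino alkoxy aluminate does not collapse until hydrolysis, so reduction should stop at the aldehyde. Benzyl and methyl aryl ethers are inert.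

Step 5
Reactants: 4 1-(6-bromo-2,3,4-trimethoxyphenyl)-2-diazoethan-1-one, 7 3,5-bis(benzyloxy)-4-methoxybenzaldehyde, 8 methanol
Product: 10 (2R,3R)-3-[3,5-bis(benzyloxy)-4-methoxyphenyl]-1-(6-bromo-2,3,4-trimethoxyphenyl)-3-hydroxy-2-methoxypropan-1-one, via oxonium ylide 9 (not isolated)
Conditions: Rh2(OAc)4 (2 mol %), TRIP [3,3′-bis(2,4,6-triisopropylphenyl)-1,1′-binaphthyl-2,2′-diyl hydrogen phosphate] (10 mol %, the enantiomer that furnishes (2R,3R)-10), 4 Å molecular sieves, CH2Cl2, −20 °C, slow addition of 4
Reagents that add atoms: none
Why: Rh2(OAc)4 releases N2 from 4 and gives an electrophilic rhodium carbene at the future C3, to which 8 adds through oxygen to give the protic oxonium ylide 9 (metal-bound or as its enol). The phosphoric acid holds this nucleophile through its phosphoryl oxygen and activates the carbonyl group of 7 through its acidic O–H, so that C–C bond formation overtakes the 1,2-proton shift that would end in simple O–H insertion. The closest known reaction type is the cooperative dirhodium/chiral Brønsted acid three-component aldol- or Mannich-type trapping of alcohol-derived oxonium ylides of diazo carbonyl compounds. No ring is closed; two skeletal bonds (C3–OMe and C2–C3) are formed. Both stereocentres arise in the one C–C bond-forming event: the absolute configuration is controlled by the chiral pocket of the acid, whose 3,3′-aryl groups choose the face of the bound aldehyde, and the anti relation by the arrangement in which the aryl group of 7 points away from the bulky, twisted aroyl group of the enol. The selectivity needed is trapping over O–H insertion and anti over syn: slow addition of 4, only a slight excess of 8, low temperature and molecular sieves keep free proton donors scarce, and 7 cannot enolise and is more electrophilic than its oxygen count suggests because its para methoxy group is twisted out of conjugation by two ortho substituents. The ortho bromine of 4 is a spectator here and is kept for step 6.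

Step 6
Reactants: 10 (2R,3R)-3-[3,5-bis(benzyloxy)-4-methoxyphenyl]-1-(6-bromo-2,3,4-trimethoxyphenyl)-3-hydroxy-2-methoxypropan-1-one
Product: 11 (2R,3R)-2-[3,5-bis(benzyloxy)-4-methoxyphenyl]-3,5,6,7-tetramethoxy-2,3-dihydro-4H-chromen-4-one
Conditions: Pd(OAc)2 (5 mol %), 2-(di-tert-butylphosphino)-1,1′-binaphthyl (10 mol %), Cs2CO3, toluene, 65 °C
Reagents that add atoms: none
Why: Intramolecular palladium-catalysed aryl C–O coupling (Buchwald–Hartwig etherification): oxidative addition of zerovalent palladium into the C8a–Br bond, alkoxide binding and reductive elimination close the six-membered ring. The carbinol C–O bond is not broken, so C2 is retained, and the bulky electron-rich phosphine should favour reductive elimination over β-hydride elimination. Any epimerisation at C3 under the carbonate base should drain towards the trans-diequatorial product.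

Step 7
Reactants: 11 (2R,3R)-2-[3,5-bis(benzyloxy)-4-methoxyphenyl]-3,5,6,7-tetramethoxy-2,3-dihydro-4H-chromen-4-one
Product: 12 (2R,3R)-2-(3,5-dihydroxy-4-methoxyphenyl)-3,5,6,7-tetramethoxy-2,3-dihydro-4H-chromen-4-one
Conditions: H2 (1 atm), Pd/C, EtOAc/MeOH, rt
Reagents that add atoms: none
Why: Catalytic hydrogenolysis of the two benzyl aryl ethers under neutral conditions; the electron-rich aryl ketone and the cyclic benzylic C2–O1 bond should react much more slowly at one atmosphere and room temperature. Neither stereocentre is involved.

## Compound list

1 | 5-bromo-1,2,3-trimethoxybenzene | COc1cc(Br)cc(OC)c1OC | starting material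
2 | 1-(6-bromo-2,3,4-trimethoxyphenyl)ethan-1-one | COc1cc(Br)c(C(C)=O)c(OC)c1OC | intermediate
3 | 1-(6-bromo-2,3,4-trimethoxyphenyl)-4,4,4-trifluorobutane-1,3-dione | COc1cc(Br)c(C(=O)CC(=O)C(F)(F)F)c(OC)c1OC | intermediate (not isolated)
4 | 1-(6-bromo-2,3,4-trimethoxyphenyl)-2-diazoethan-1-one | COc1cc(Br)c(C(=O)C=[N+]=[N-])c(OC)c1OC | intermediate
5 | methyl 3,5-dihydroxy-4-methoxybenzoate | COC(=O)c1cc(O)c(OC)c(O)c1 | starting material
6 | methyl 3,5-bis(benzyloxy)-4-methoxybenzoate | COC(=O)c1cc(OCc2ccccc2)c(OC)c(OCc2ccccc2)c1 | intermediate
7 | 3,5-bis(benzyloxy)-4-methoxybenzaldehyde | COc1c(OCc2ccccc2)cc(C=O)cc1OCc1ccccc1 | intermediate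
8 | methanol | CO | starting material
9 | methyl[2-(6-bromo-2,3,4-trimethoxyphenyl)-2-oxoethyl]oxonium ylide (carbanion on the carbon between oxygen and carbonyl; equivalent to its enol) | COc1cc(Br)c(c(OC)c1OC)C(=O)[CH-][OH+]C | intermediate (not isolated)
10 | (2R,3R)-3-[3,5-bis(benzyloxy)-4-methoxyphenyl]-1-(6-bromo-2,3,4-trimethoxyphenyl)-3-hydroxy-2-methoxypropan-1-one | COc1cc(Br)c(c(OC)c1OC)C(=O)[C@H](OC)[C@@H](c1cc(OCc2ccccc2)c(OC)c(OCc2ccccc2)c1)O | intermediate
11 | (2R,3R)-2-[3,5-bis(benzyloxy)-4-methoxyphenyl]-3,5,6,7-tetramethoxy-2,3-dihydro-4H-chromen-4-one | COc1cc2c(c(OC)c1OC)C(=O)[C@H](OC)[C@@H](c1cc(OCc3ccccc3)c(OC)c(OCc3ccccc3)c1)O2 | intermediate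
12 | (2R,3R)-2-(3,5-dihydroxy-4-methoxyphenyl)-3,5,6,7-tetramethoxy-2,3-dihydro-4H-chromen-4-one | COc1cc2c(c(OC)c1OC)C(=O)[C@H](OC)[C@@H](c1cc(O)c(OC)c(O)c1)O2 | target

## Step count and risks

Total: 7 steps. Longest linear sequence: 5 steps (1 → 2 → 4 → 10 → 11 → 12, or equally 5 → 6 → 7 → 10 → 11 → 12).

Step 5 (key step).
- What may go wrong: proton transfer within the ylide may outrun addition to the aldehyde, so that only O–H insertion takes place. The acid-bound transition state may favour the syn arrangement or discriminate poorly between the aldehyde faces. The carbene may also be captured by the neighbouring ring A methoxy oxygen and drained into rearrangement.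
- Fallback: the two bond formations are separated. It sets out from 4 and 8. Rh2(OAc)4 in CH2Cl2 with an excess of 8 should give, by plain O–H insertion, 1-(6-bromo-2,3,4-trimethoxyphenyl)-2-methoxyethan-1-one F1. Me3SiOTf/Et3N should convert it into {[(Z)-1-(6-bromo-2,3,4-trimethoxyphenyl)-2-methoxyethenyl]oxy}trimethylsilane F2. A Mukaiyama aldol addition of F2 to 7, mediated by SiCl4 and a chiral bisphosphoramide Lewis base at −78 °C, proceeds through an open transition state that is normally anti-selective, with the silicon-bound chiral base choosing the aldehyde face. This comes back to the route at 10.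

Step 6.
- What may go wrong: retro-aldol cleavage of the β-hydroxy ketone, enolisation at C3 before closure, or β-hydride elimination from the palladium alkoxide may compete with C–O reductive elimination under the basic conditions.
- Fallback: the ketone is taken out of play during ring closure. It sets out from 10. NaBH4 in MeOH at 0 °C should give (2R,3R)-3-[3,5-bis(benzyloxy)-4-methoxyphenyl]-1-(6-bromo-2,3,4-trimethoxyphenyl)-2-methoxypropane-1,3-diol F3 as a mixture at C1. The same palladium-catalysed C–O coupling should close ring C to (2R,3S)-2-[3,5-bis(benzyloxy)-4-methoxyphenyl]-3,5,6,7-tetramethoxy-3,4-dihydro-2H-chromen-4-ol F4; the other hydroxyl could only close a four-membered ring, and neither retro-aldol cleavage nor epimerisation at C3 is possible. Oxidation of the C4 alcohol with Dess–Martin periodinane comes back to the route at 11.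

Step 1.
- What may go wrong: chelation-assisted cleavage of the methoxy group beside the new ketone by the Lewis acid, or slow acylation at a position flanked by bromine and methoxy.
- Fallback: a smaller electrophile is introduced first. It sets out from 1. Rieche formylation (Cl2CHOMe, TiCl4, CH2Cl2, −78 to 0 °C) should give 6-bromo-2,3,4-trimethoxybenzaldehyde F5, addition of MeMgBr in THF should give 1-(6-bromo-2,3,4-trimethoxyphenyl)ethan-1-ol F6, and oxidation of this benzylic alcohol with MnO2 comes back to the route at 2.

Step 4.
- What may go wrong: the tetrahedral aluminate may collapse before the quench, which leads to over-reduction past the aldehyde stage.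
- Fallback: full reduction followed by reoxidation. It sets out from 6. LiAlH4 in THF should give [3,5-bis(benzyloxy)-4-methoxyphenyl]methanol F7, and MnO2 in CH2Cl2 oxidises the benzylic alcohol and comes back to the route at 7.

## Further compounds

F1 | step 5 | 1-(6-bromo-2,3,4-trimethoxyphenyl)-2-methoxyethan-1-one | COCC(=O)c1c(Br)cc(OC)c(OC)c1OC
F2 | step 5 | {[(Z)-1-(6-bromo-2,3,4-trimethoxyphenyl)-2-methoxyethenyl]oxy}trimethylsilane | CO/C=C(\O[Si](C)(C)C)c1c(Br)cc(OC)c(OC)c1OC
F3 | step 6 | (2R,3R)-3-[3,5-bis(benzyloxy)-4-methoxyphenyl]-1-(6-bromo-2,3,4-trimethoxyphenyl)-2-methoxypropane-1,3-diol (C1 epimers) | COc1cc(Br)c(c(OC)c1OC)C(O)[C@H](OC)[C@@H](c1cc(OCc2ccccc2)c(OC)c(OCc2ccccc2)c1)O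
F4 | step 6 | (2R,3S)-2-[3,5-bis(benzyloxy)-4-methoxyphenyl]-3,5,6,7-tetramethoxy-3,4-dihydro-2H-chromen-4-ol (C4 epimers) | COc1cc2c(c(OC)c1OC)C(O)[C@H](OC)[C@@H](c1cc(OCc3ccccc3)c(OC)c(OCc3ccccc3)c1)O2
F5 | step 1 | 6-bromo-2,3,4-trimethoxybenzaldehyde | COc1cc(Br)c(C=O)c(OC)c1OC
F6 | step 1 | 1-(6-bromo-2,3,4-trimethoxyphenyl)ethan-1-ol (racemic) | COc1cc(Br)c(C(C)O)c(OC)c1OC
F7 | step 4 | [3,5-bis(benzyloxy)-4-methoxyphenyl]methanol | COc1c(OCc2ccccc2)cc(CO)cc1OCc1ccccc1
A1 | alternative 1 | 2-{3-[3,5-bis(benzyloxy)-4-methoxyphenyl]-1-[(tert-butyldimethylsilyl)oxy]-3-(ethynyloxy)-2-methoxypropyl}-3,4-dimethoxycyclobut-2-en-1-one (the two chain stereocentres that become C2 and C3 configured as in 12) | COC1C(=O)C(C(O[Si](C)(C)C(C)(C)C)[C@H](OC)[C@@H](c2cc(OCc3ccccc3)c(OC)c(OCc3ccccc3)c2)OC#C)=C1OC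
A2 | alternative 1 | 2-[3,5-bis(benzyloxy)-4-methoxyphenyl]-4-[(tert-butyldimethylsilyl)oxy]-3,5,6-trimethoxy-3,4-dihydro-2H-chromen-7-ol (C2 and C3 as in 12, C4 epimers) | COc1c(O)cc2c(c1OC)C(O[Si](C)(C)C(C)(C)C)[C@H](OC)[C@@H](c1cc(OCc3ccccc3)c(OC)c(OCc3ccccc3)c1)O2
A3 | alternative 2 | 1-(6-{[3,5-bis(benzyloxy)-4-methoxyphenyl]methoxy}-2,3,4-trimethoxyphenyl)-2-diazoethan-1-one | COc1cc(OCc2cc(OCc3ccccc3)c(OC)c(OCc3ccccc3)c2)c(C(=O)C=[N+]=[N-])c(OC)c1OC
A4 | alternative 2 | (2S)-2-[3,5-bis(benzyloxy)-4-methoxyphenyl]-5,6,7-trimethoxy-2,3-dihydro-4H-chromen-4-one | COc1cc2c(c(OC)c1OC)C(=O)C[C@@H](c1cc(OCc3ccccc3)c(OC)c(OCc3ccccc3)c1)O2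
A5 | alternative 3 | methyl 4-{(2R,3R)-2-[3,5-bis(benzyloxy)-4-methoxyphenyl]-3-methoxy-4-oxo-3,4-dihydro-2H-pyran-6-yl}-2-methoxy-3-oxobutanoate (side-chain C2 epimers) | COC(=O)C(OC)C(=O)CC1=CC(=O)[C@H](OC)[C@@H](c2cc(OCc3ccccc3)c(OC)c(OCc3ccccc3)c2)O1
A6 | alternative 3 | (2R,3R)-2-[3,5-bis(benzyloxy)-4-methoxyphenyl]-5,7-dihydroxy-3,6-dimethoxy-2,3-dihydro-4H-chromen-4-one | COc1c(O)cc2c(c1O)C(=O)[C@H](OC)[C@@H](c1cc(OCc3ccccc3)c(OC)c(OCc3ccccc3)c1)O2
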